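Start from a one-step world: one incoming ligand per starting complex, and the product stops at the complex with one exchanged. Tuesday's readings refuse that world.

| setting | Tuesday's | grey | blue | green |
|---|---|---|---|---|
| starting complex | 0.38 M | 0.25 M | 0.25 M | 0.25 M |
| incoming ligand | 0.80 equiv | 0.800 equiv | 3.00 equiv | 4.00 equiv |
| remark | run made earlier |  |  |  |
| time |  | 25 h | 25 h | 25 h |

- Tuesday's (time / h: complex with two exchanged / %, starting complex / %): 0.667: 0, 96.1; 1.50: 1.5, 90.7; 3.00: 5.7, 83.4; 5.00: 10.3, 76.5; 6.00: 12.2, 72.5; 8.00: 15.5, 67.5

(readings scatter by 0.5 percentage points)

- steps thought possible: starting complex + incoming ligand -> leaving ligand + complex with one exchanged; complex with one exchanged + incoming ligand -> leaving ligand + complex with two exchanged; starting complex <-> dormant form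
- no earlier run changes the charge of incoming ligand; that part of a forecast is a guess

* how much complex with two exchanged is there at the end, in percent of the starting complex charged: for each flask in turn (grey, blue, green)

Read Tuesday's run: the complex with two exchanged stands at 0% after 0.667 h, then at 15.5% after 8.00 h, so it appears late and a second exchange follows the first. Between 5.00 h and 8.00 h it gains 5.2 percentage points while the starting complex loses 9 points. But 17.0% is unaccounted for at 8.00 h, and these readings do not split it between the complex with one exchanged and the dormant form.

Take the second exchange as quick, as a working assumption, and charge each finished complex two incoming ligands. Grey's ligand ceiling is then 0.400 per starting complex charged: the equivalents charged divided by two, the most complex with two exchanged that the incoming ligand can make. Grey's incoming ligand is the limiting reagent, since that ceiling is lower than the starting complex charged. Blue's ceiling is 1.50 and green's 2.00, both higher than the starting complex charged. Expect grey under its ceiling, and in blue and green expect the starting complex charged to be the cap.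

The forecast says 25%, 86% and 91%, adding for blue and green: “The yield is then limited by what is trapped as dormant form”.

The flasks give 26.3% in grey, 81.8% in blue and 90.4% in green.

    starting complex + incoming ligand → leaving ligand + complex with one exchanged (k = 0.00318 L mol⁻¹ min⁻¹)
    complex with one exchanged + incoming ligand → leaving ligand + complex with two exchanged (k = 0.0200 L mol⁻¹ min⁻¹)
    starting complex ⇌ dormant form (K = 2.10, k = 1.52 × 10⁻⁴ min⁻¹)

Grey ends lower than its ceiling of 0.400, with 22% of its incoming ligand and 49.7% of its starting complex still there. After 250 h, grey holds 36.6% complex with two exchanged, still lower than that ceiling, with incoming ligand down to 0.0104% of its charge. Blue's ceiling of 1.50 stands higher than its starting complex charged, and at the end blue still has 45% of its incoming ligand free.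

Readings and results stem from a simulated flask from invented constants; noise was put on by code.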